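The target is the head-to-tail dimer of 7-methoxy-2,2-dimethyl-6-vinyl-2H-chromene, so one monomer serves both halves: asymmetric hydrovinylation sets the benzylic stereocentre and cross-metathesis joins the halves as the E-olefin. The pyran ring of the monomer is made one atom too small and then enlarged: a 2,2-dimethyl-2,3-dihydrobenzofuran bearing CH2OH at C3 undergoes a Wagner–Meerwein shift that delivers the 2H-chromene with its C3=C4 olefin in one operation. The step exploits that chromene C4 is ortho (through C4a–C8a) to O1 and para to the 7-methoxy group, so the ring-expanded C4 cation is doubly donor-stabilised, and that C2 is quaternary, so proton loss can only give C3=C4.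

Key step: step 4

Assumption: the enantiomer of the phosphoramidite ligand in step 6 is the one that delivers the S-olefin; the sense of induction on this vinylarene is to be assigned on the first run and the antipodal ligand used if required.

Step 1
Reactants: 1 1-bromo-2,4-dimethoxybenzene; 2 2-bromo-2-methylpropanoyl bromide
Product: 4 5-bromo-6-methoxy-2,2-dimethylbenzofuran-3(2H)-one, via bromoketone 3 (not isolated)
Conditions: AlCl3 (2.5 equiv), CH2Cl2, 0 °C → 40 °C; aq. HCl work-up
Reagents that add atoms: none
Why: Friedel–Crafts acylation should occur at C5 of 1 (para to the 2-OMe, ortho to the 4-OMe, the only unhindered doubly activated site), after which the ortho-methoxy oxygen displaces the AlCl3-activated tertiary α-bromide (5-exo) and the methyloxonium ion is demethylated by halide (cyclodemethylation), a known one-pot entry to 2,2-dimethylbenzofuran-3(2H)-ones.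

Step 2
Reactants: 4 5-bromo-6-methoxy-2,2-dimethylbenzofuran-3(2H)-one
Product: 5 5-bromo-6-methoxy-2,2-dimethyl-3-methylidene-2,3-dihydrobenzofuran
Conditions: Ph3PCH3Br (3.0 equiv), KOtBu (2.8 equiv), toluene, rt → 90 °C
Reagents that add atoms: methyltriphenylphosphonium bromide, C[P+](c1ccccc1)(c1ccccc1)c1ccccc1.[Br-]
Why: Wittig methylenation; the ketone has no α-hydrogen, so enolisation cannot compete and forcing conditions can be applied to the hindered, donor-deactivated carbonyl group.

Step 3
Reactants: 5 5-bromo-6-methoxy-2,2-dimethyl-3-methylidene-2,3-dihydrobenzofuran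
Product: 7 (5-bromo-6-methoxy-2,2-dimethyl-2,3-dihydrobenzofuran-3-yl)methanol (racemic), via B-alkyl-9-BBN adduct 6 (not isolated)
Conditions: 9-BBN (1.5 equiv), THF, 0 → 50 °C; then NaOH, H2O2, 0 °C → rt
Reagents that add atoms: hydrogen peroxide, OO
Why: Hydroboration–oxidation: boron should add to the unhindered terminal carbon of the 1,1-disubstituted olefin (anti-Markovnikov) and oxidation with retention gives the primary alcohol; the new C3 centre is racemic and is erased in step 4.

Step 4
Reactants: 7 (5-bromo-6-methoxy-2,2-dimethyl-2,3-dihydrobenzofuran-3-yl)methanol (racemic)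
Product: 9 6-bromo-7-methoxy-2,2-dimethyl-2H-chromene, via primary triflate 8 (not isolated)
Conditions: Tf2O (1.2 equiv), 2,6-di-tert-butyl-4-methylpyridine (3 equiv), CH2Cl2 (0.02 M), −78 → 0 °C
Reagents that add atoms: none
Why: O-Triflation gives the primary triflate 8, which should ionise with anchimeric assistance: the ring bond anti to the leaving group (C3–C3a through an aryl-bridged phenonium ion followed by a 1,2-hydride shift, or C3–C2 pushed by the O1 lone pair) migrates to the exocyclic carbon, so the five-membered ring grows by one carbon. Both channels converge on the chroman-4-yl cation, which is benzylic, ortho to O1 and para to the 7-methoxy group, and loss of H-3 to the hindered base gives the C3=C4 olefin, the only one possible because C2 is quaternary. The closest known reaction type is the Wagner–Meerwein (Demjanov-type) ring expansion of cycloalkylmethyl sulfonates, including the aryl-assisted enlargement of 3-(halomethyl)indolines and 3-(halomethyl)dihydrobenzofurans to six-membered rings. No ring is closed by cyclisation; the six-membered ring arises by 1,2-shift ring expansion of the existing five-membered ring. No stereocentre is formed, and the racemic C3 centre of 7 becomes sp2. The step needs the ring-bond shift to beat the 1,2-hydride shift from C3, a methyl shift from C2 and O1 participation (ring contraction to an isopropenyl-dihydrobenzofuran); the electron-rich arene, the stability of the C4 cation, low temperature, high dilution and a non-nucleophilic base are relied on to secure this.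

Step 5
Reactants: 9 6-bromo-7-methoxy-2,2-dimethyl-2H-chromene
Product: 10 7-methoxy-2,2-dimethyl-6-vinyl-2H-chromene
Conditions: vinylboronic acid pinacol ester (1.5 equiv), Pd(dppf)Cl2 (3 mol %), K2CO3, 1,4-dioxane/H2O, 80 °C, BHT
Reagents that add atoms: vinylboronic acid pinacol ester, C=CB1OC(C)(C)C(C)(C)O1
Why: Suzuki–Miyaura coupling of the aryl bromide with the vinylboronate; the hindered chromene olefin and the ether groups should be inert under these mildly basic conditions.

Step 6
Reactants: 10 7-methoxy-2,2-dimethyl-6-vinyl-2H-chromene
Product: 11 (S)-6-(but-3-en-2-yl)-7-methoxy-2,2-dimethyl-2H-chromene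
Conditions: [(η3-allyl)NiBr]2 (1 mol %), Feringa-type binaphthol bis(1-phenylethyl)amine phosphoramidite (2 mol %), NaBArF4, ethylene (1 atm), CH2Cl2, −70 °C
Reagents that add atoms: ethylene, C=C
Why: Ni-catalysed asymmetric hydrovinylation of a vinylarene: the cationic Ni–H adds Markovnikov to give an η3-benzyl complex, ethylene inserts at the benzylic carbon and β-hydride elimination releases the 3-aryl-1-butene; the chiral phosphoramidite on nickel controls the new stereocentre (catalyst control), and the internal, hindered chromene olefin should not compete.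

Step 7
Reactants: 11 (S)-6-(but-3-en-2-yl)-7-methoxy-2,2-dimethyl-2H-chromene; 10 7-methoxy-2,2-dimethyl-6-vinyl-2H-chromene (3 equiv)
Product: 12 6-[(1E,3S)-3-(7-methoxy-2,2-dimethyl-2H-chromen-6-yl)but-1-en-1-yl]-7-methoxy-2,2-dimethyl-2H-chromene
Conditions: Hoveyda–Grubbs II (5 mol %), 1,4-benzoquinone (10 mol %), CH2Cl2, 40 °C, argon sparge
Reagents that add atoms: none
Why: Olefin cross-metathesis between an α-branched terminal olefin and a styrene should give the thermodynamically favoured E-styrenyl olefin with loss of ethylene; the stereocentre is not involved, and the 2,2-disubstituted chromene olefins are too hindered and unstrained to react.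

Compound list
1 | 1-bromo-2,4-dimethoxybenzene | COc1ccc(Br)c(OC)c1 | starting material
2 | 2-bromo-2-methylpropanoyl bromide | CC(C)(Br)C(=O)Br | starting material
3 | 2-bromo-1-(5-bromo-2,4-dimethoxyphenyl)-2-methylpropan-1-one (forms in the flask, not isolated) | COc1cc(OC)c(cc1Br)C(=O)C(C)(C)Br | intermediate
4 | 5-bromo-6-methoxy-2,2-dimethylbenzofuran-3(2H)-one | COc1cc2OC(C)(C)C(=O)c2cc1Br | intermediate
5 | 5-bromo-6-methoxy-2,2-dimethyl-3-methylidene-2,3-dihydrobenzofuran | COc1cc2OC(C)(C)C(=C)c2cc1Br | intermediate
6 | 9-[(5-bromo-6-methoxy-2,2-dimethyl-2,3-dihydrobenzofuran-3-yl)methyl]-9-borabicyclo[3.3.1]nonane, racemic (forms in the flask, not isolated) | COc1cc2OC(C)(C)C(CB3C4CCCC3CCC4)c2cc1Br | intermediate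
7 | (5-bromo-6-methoxy-2,2-dimethyl-2,3-dihydrobenzofuran-3-yl)methanol, racemic | COc1cc2OC(C)(C)C(CO)c2cc1Br | intermediate
8 | (5-bromo-6-methoxy-2,2-dimethyl-2,3-dihydrobenzofuran-3-yl)methyl trifluoromethanesulfonate, racemic (forms in the flask, not isolated) | COc1cc2OC(C)(C)C(COS(=O)(=O)C(F)(F)F)c2cc1Br | intermediate
9 | 6-bromo-7-methoxy-2,2-dimethyl-2H-chromene | COc1cc2OC(C)(C)C=Cc2cc1Br | intermediate
10 | 7-methoxy-2,2-dimethyl-6-vinyl-2H-chromene | COc1cc2OC(C)(C)C=Cc2cc1C=C | intermediate
11 | (S)-6-(but-3-en-2-yl)-7-methoxy-2,2-dimethyl-2H-chromene | C=C[C@H](C)c1cc2c(cc1OC)OC(C)(C)C=C2 | intermediate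
12 | 6-[(1E,3S)-3-(7-methoxy-2,2-dimethyl-2H-chromen-6-yl)but-1-en-1-yl]-7-methoxy-2,2-dimethyl-2H-chromene | COc1cc2c(cc1/C=C/[C@H](C)c1cc3c(cc1OC)OC(C)(C)C=C3)C=CC(C)(C)O2 | target

Total step count: 7. Longest linear sequence: 7 steps (1 → 4 → 5 → 7 → 9 → 10 → 11 → 12); compound 10 is used twice, in steps 6 and 7.

Steps most likely to fail

Step 4. The ionisation may leak into other shift manifolds: a 1,2-hydride shift from C3 followed by a methyl shift from C2, or O1 participation with ring contraction. The chroman-4-yl cation may also be captured by the electron-rich product olefin (cationic dimerisation). The fallback sets out from ketone 4 and keeps the one-carbon ring enlargement but moves it to the carbonyl stage. Lewis-acid-promoted homologation of 4 with trimethylsilyldiazomethane (BF3·OEt2, CH2Cl2, −78 → 0 °C, then acidic desilylation) should insert CH2 by aryl migration to give 6-bromo-7-methoxy-2,2-dimethylchroman-3-one F1. Condensation with tosylhydrazide (MeOH, 50 °C) gives the tosylhydrazone of 6-bromo-7-methoxy-2,2-dimethylchroman-3-one F2. Aprotic Bamford–Stevens decomposition (NaOMe, diglyme, 140 °C) generates the C3 carbene, whose 1,2-hydrogen shift from C4 gives the C3=C4 olefin and returns to the route at 9. Should the homologation insert on the other side of the carbonyl, the regioisomeric 4-ketone would converge on the same olefin through the same two operations.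

Step 6. The ortho-methoxy group may chelate nickel and slow turnover, the enantiofacial discrimination may be insufficient, the acid-sensitive vinylarene may dimerise under the cationic hydride, and the product may isomerise to the conjugated 2-aryl-2-butene. The fallback sets out from 10 and separates the C–H and C–C bond formations. Copper-hydride-catalysed Markovnikov hydroboration (CuCl, NaOtBu, DTBM-SEGPHOS, HBpin, toluene, rt) should give (R)-2-[1-(7-methoxy-2,2-dimethyl-2H-chromen-6-yl)ethyl]-4,4,5,5-tetramethyl-1,3,2-dioxaborolane F3. Zweifel olefination (vinylmagnesium bromide, THF, −78 °C; I2; NaOMe) transfers the benzylic carbon to the vinyl group with retention and returns to the route at 11.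

Step 7. The ortho-methoxystyrene may park ruthenium as a chelated carbene, homodimerisation of 10 may consume the partner, and ruthenium hydrides may migrate the terminal olefin of 11 into conjugation and erase the stereocentre. The fallback sets out from 9 and 11 and forms the aryl–vinyl bond instead of the C=C bond. Bromine–lithium exchange on 9 (n-BuLi, THF, −78 °C), borylation with B(OiPr)3 and aqueous work-up give (7-methoxy-2,2-dimethyl-2H-chromen-6-yl)boronic acid F4. Oxidative Heck arylation of 11 with F4 (Pd(OAc)2/1,2-bis(phenylsulfinyl)ethane, benzoquinone, AcOH, dioxane, rt) proceeds without palladium hydride chain-walking and should give the E-styrenyl olefin, returning to the route at 12.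

Further compounds
F1 | step 4 | 6-bromo-7-methoxy-2,2-dimethylchroman-3-one | COc1cc2OC(C)(C)C(=O)Cc2cc1Br
F2 | step 4 | N'-(6-bromo-7-methoxy-2,2-dimethylchroman-3-ylidene)-4-methylbenzenesulfonohydrazide | COc1cc2OC(C)(C)C(=NNS(=O)(=O)c3ccc(C)cc3)Cc2cc1Br
F3 | step 6 | (R)-2-[1-(7-methoxy-2,2-dimethyl-2H-chromen-6-yl)ethyl]-4,4,5,5-tetramethyl-1,3,2-dioxaborolane | CC1(C)OB(OC1(C)C)[C@H](C)c1cc2c(cc1OC)OC(C)(C)C=C2
F4 | step 7 | (7-methoxy-2,2-dimethyl-2H-chromen-6-yl)boronic acid | COc1cc2OC(C)(C)C=Cc2cc1B(O)O
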